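Readings and results were generated by integration from invented constants.

Alder, maple, north-west and south carry the same starting material, initiator and transfer agent, with c(transfer agent) = 0.0900 M; what differs is the equivalents of coupling partner, so I set the two earlier runs against each other.

| flask | starting material | coupling partner | transfer agent | initiator | remark | time |
|---|---|---|---|---|---|---|
| alder | 0.30 M | 1.4 equiv (fed, over 3.0 h) | 0.090 M | 3.6 mol% | run made earlier; the fed solution adds 0.25 times the starting volume |  |
| maple | 0.30 M | 3.4 equiv (fed, over 3.0 h) | 0.090 M | 3.6 mol% | run made earlier; the fed solution adds 0.25 times the starting volume |  |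
| north-west | 0.30 M | 1.20 equiv (fed, over 3.0 h) | 0.0900 M | 3.6 mol% | the fed solution adds 0.25 times the starting volume | 15 h |
| south | 0.30 M | 2.40 equiv (fed, over 3.0 h) | 0.0900 M | 3.6 mol% | the fed solution adds 0.25 times the starting volume | 15 h |

- alder (time / h: starting material / %, target / %): 1.33: 97.9, 0; 4.00: 92.7, 2.1; 8.00: 84.9, 5.5; 10.0: 83.5, 4.9; 15.0: 78.6, 8.0
- maple (time / h: starting material / %, target / %): 1.33: 97.2, 0.7; 2.50: 93.4, 2.1; 4.00: 86.1, 4.7; 8.00: 70.0, 12.4; 15.0: 59.1, 18.6

(each reading ± 1 percentage point)

- every charge counts on the volume at the start, and the solution that is fed holds the whole dose
- what has gone from starting material into another species counts as reacted, even if it can come back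

- part of the starting material that has reacted at the end, north-west
- part of the starting material that has reacted at the end, south
- what raising the equivalents of coupling partner from its lowest to its highest value here does to the part of the starting material that has reacted (changes below 5 percentage points count as none) (no change / it falls / it rises)

To whoever takes over the bench: at 15.0 h alder has lost 21.4 % of its starting material and holds 8.0 % target, while maple has lost 40.9 % and holds 18.6 %. Target grows by a factor of 2.33 for 2.43 in equivalents, so I scale target with the equivalents. The extra starting material lost from alder to maple, divided by the extra target, is 1.84; this cost per target is a reading, and the line through both runs leaves 6.68 % lost at zero target.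

When you come at 15 h, I expect 6.86 % target in north-west, scaled from alder, and 13.1 % in south, scaled from maple. Put back into the line, these give 19.3 % and 30.8 % reacted. Leave the initiator and transfer agent as charged, since the line is read at those charges. The forecast, which reads the loss as “nearly first order in partner”, gives 19 % and 32 %, and for the trend, it rises; on south it stands higher than mine by 1.2 percentage points.

The flask gives 18.2 % for north-west and 30.1 % for south, and for the trend, it rises, by 12 points.

    initiator → 2 initiating radical (k = 0.00230 min⁻¹)
    starting material + initiating radical → capped initiator + first chain carrier (k = 20000 M⁻¹ s⁻¹)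
    coupling partner + first chain carrier → target + second chain carrier (k = 2.10 × 10⁵ M⁻¹ min⁻¹)
    starting material + second chain carrier → by-product + first chain carrier (k = 2.90 × 10⁵ M⁻¹ min⁻¹)
    transfer agent + first chain carrier → side product + idle radical (kL = 13000 M⁻¹ s⁻¹)
    2 idle radical → ended radicals (k = 2.00 × 10⁶ M⁻¹ s⁻¹)
    2 first chain carrier → ended chains (k = 1.20 × 10⁹ M⁻¹ s⁻¹)
    starting material + by-product ⇌ idle adduct, settled at all times (K = 590 M⁻¹)

With the targets that stand at the end, 5.99 % and 12.0 %, the cost per target gives 17.7 % and 28.8 %. In north-west the idle adduct, at 5.94 %, stands level with target and counts as reacted. The neighbour of south, charged with 0.036 M of transfer agent and the same initiator, ends with 36.6 % target. The same line gives it 74.0 % reacted, and that flask shows 78.4 %.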